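The earlier runs and the new flask stem from a simulated flask for an exercise, and the scatter is random.

The alder run, with 7.5 mol% of free catalyst at 0 °C, showed 9.8% of target after 0.833 d, and I started my reckoning for the new flasks from that first reading.

all flasks: substrate 0.34 M; impurity 16 mM
- larch: free catalyst 3.4 mol%; temperature −25 °C; run made earlier
- alder: free catalyst 7.5 mol%; temperature 0 °C; run made earlier
- noon: free catalyst 5 mol%; temperature 0 °C; time 3.0 d
- autumn: free catalyst 5 mol%; temperature −20 °C; time 3.0 d
- dawn: free catalyst 5 mol%; temperature 20 °C; time 3.0 d

| run | time / d | target / % |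
|---|---|---|
| larch | 0.833 | 0 |
| larch | 2.00 | 0 |
| larch | 6.00 | 1.9 |
| larch | 15.0 | 1.7 |
| alder | 0.833 | 9.8 |
| alder | 1.67 | 18.3 |
| alder | 2.50 | 25.2 |
| alder | 4.00 | 34.7 |

(readings scatter by 1 percentage point)

* which flask leads in amount of target, in percent of the substrate charged ("all alike" within 1.5 percentage points) (noon / autumn / dawn / all alike)
* how much target is there at the end, in percent of the substrate charged: noon
* how much target is there at the end, in percent of the substrate charged: autumn
* how much target is there at the end, in percent of the substrate charged: dawn

- in a conversion other conformer counts as not yet reacted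

Taking target as substrate gone, I read from alder a pseudo-first-order constant of 0.124 d⁻¹, and so a reach rate of 1.65 d⁻¹: the natural logarithm of the charge over the fraction left, per day and per unit of loading fraction, at 0.34 M of substrate and 0 °C. It is a reading, with a scatter of 1 percentage point on 9.8%.

I turned the loading first. By hand it multiplies the reach rate, so I put noon, at 5 mol%, at 0.0825 d⁻¹ to begin with. Time multiplies again, and over 3.0 d noon's plain reach came to 0.248.

Then I turned to the impurity, which is 4.71% of the substrate, less than noon's loading. Had it bound catalyst at once, alder's constant should have held steady afterwards. But across its last pair of readings that constant read 0.0906 d⁻¹, lower than at first, so I took the loss as slow and in step with reach. Alder's drop, itself read off scattered readings, gave a loss of 6.24% of loading per unit of reach, and so, as my estimate and not as a bound, a working ceiling on reach of 0.802 for noon's loading. With the plain reach bent exponentially toward that ceiling, I expected 19.2% of target at noon.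

Temperature came last. Larch's 1.9% after 6.00 d, a single reading with a scatter of 1 point, set against alder, read roughly as an activation energy of 64.6 kJ mol⁻¹. Keeping the ceiling unchanged with temperature, I expected 2.54% in autumn and 50.7% at dawn, so dawn led by my reckoning.

The forecast, which differed from my figures, named dawn, with 4.5% for noon, 0.7% for autumn and 15% for dawn, reasoning that at noon “only about 0.3 mol% (1 mM) stays free”.

The flasks gave 19.2% at noon, 2.44% in autumn and 47.3% at dawn, so dawn led.

    substrate ⇌ other conformer (K = 4.00, k = 7.10 × 10⁻⁵ min⁻¹, Ea = 105 kJ mol⁻¹, ΔH = −39.0 kJ mol⁻¹)
    substrate + free catalyst → free catalyst + target (k = 0.0400 L mol⁻¹ min⁻¹, Ea = 73.0 kJ mol⁻¹)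
    free catalyst + other conformer → free catalyst + isomer of the product (k = 0.750 L mol⁻¹ min⁻¹, Ea = 50.0 kJ mol⁻¹)
    substrate → decomposition product (k = 9.60 × 10⁻⁸ min⁻¹, Ea = 113 kJ mol⁻¹)
    free catalyst + impurity → spent catalyst (k = 0.160 L mol⁻¹ min⁻¹, Ea = 73.0 kJ mol⁻¹)
    (constants at 20 °C)

After 3.00 d, noon held 45.7% of its catalyst free and 42% of its impurity, with 80% of the substrate left, a reach of 0.228 against the plain 0.248 from the reach rate. The neighbour with 1.4 M of substrate kept the same loading, so I scaled the plain reach by the strength ratio 4.12. That gave 36.0% of substrate left, and that neighbour held 33%.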